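The route rests on disconnecting the C7–C8 bond of the cyclohepta[b]furan-2-one (O1, C2, C3, C3a, C4–C8, C8a; side chain C1'–C4'). The fully substituted C7 carries both the ring carbon C8 and the side-chain carbon C1', so a rhodium-catalysed hydroacylation of an alkyne C7≡C1' by an aldehyde at C8 closes the seven-membered ketone and fixes the exocyclic (E)-C7=C1' alkene in one operation. The precursor is an all-cis γ-lactone (C3 methyl, C3a chain, C8a formyl) whose chain C4–C5–C6 ends in the internal alkyne bearing the silylated C3' carbinol; all stereocentres except C7 and C8 are already in place.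

Key step: step 18

Remark: TBS = tert-butyldimethylsilyl, TES = triethylsilyl; the locants above are used for all intermediates.
Remark: the hydroxy ester is used as its (R)-enantiomer, because its ester carbon becomes C5 and its hydroxymethyl carbon C7, which gives (6S).
Remark: the key-step precursor 22 has the methyl group α to the lactone carbonyl, so it is a 4-methyl-3-alkyl-5-oxooxolane-2-carbaldehyde.
Remark: between steps 10 and 17 the lactone is carried as its methyl lactol acetal (both anomers), because a lithium acetylide would attack or enolise the all-cis lactone.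

Step 1
Reactants: 1 methyl (4S)-2,2-dimethyl-1,3-dioxolane-4-carboxylate; 2 ethyl propanoate
Product: 3 ethyl 3-[(4S)-2,2-dimethyl-1,3-dioxolan-4-yl]-2-methyl-3-oxopropanoate
Conditions: LiN(i-Pr)2 (2.2 equiv), 2 (2.2 equiv), THF, −78 °C; then 1, −78 °C; aq. NH4Cl
Reagents that add atoms: none
Why: Crossed Claisen condensation, in which the ester enolate should acylate the activated α-alkoxy ester faster than it deprotonates it and the product rests as its 1,3-dicarbonyl enolate, so that the dioxolane stereocentre is not touched.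

Step 2
Reactants: 3 β-keto ester
Product: 4 (5S)-4-hydroxy-5-(hydroxymethyl)-3-methylfuran-2(5H)-one
Conditions: TFA/H2O (9:1), 0 °C to rt; evaporation with toluene
Reagents that add atoms: none
Why: Acetal hydrolysis frees the diol and the secondary hydroxyl should lactonise onto the β-keto ester (5-exo-trig transesterification) to the tetronic acid, the five-membered vinylogous acid being the thermodynamic sink; C5 is the old dioxolane carbon and is not involved.

Step 3
Reactants: 4 tetronic acid diol
Product: 5 (5S)-5-[(TBS-oxy)methyl]-4-hydroxy-3-methylfuran-2(5H)-one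
Conditions: TBSCl (1.1 equiv), imidazole, DMF, 0 °C
Reagents that add atoms: tert-butyldimethylsilyl chloride CC(C)(C)[Si](C)(C)Cl
Why: Silylation of the primary alcohol, selective because the acidic tetronic enol can only form a labile vinylogous silyl ester that passes its silyl group on or is hydrolysed on work-up.

Step 4
Reactants: 5 silylated tetronic acid
Product: 6 (2S)-2-[(TBS-oxy)methyl]-4-methyl-5-oxo-2,5-dihydrofuran-3-yl trifluoromethanesulfonate
Conditions: Tf2O, i-Pr2NEt, CH2Cl2, −78 °C
Reagents that add atoms: trifluoromethanesulfonic anhydride O=S(=O)(OS(=O)(=O)C(F)(F)F)C(F)(F)F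
Why: O-sulfonylation of the tetronic enol gives the vinylogous acyl triflate for cross-coupling, and the hindered non-nucleophilic base at low temperature should leave the C5–H stereocentre alone.

Step 5
Reactants: 7 methyl (2R)-3-hydroxy-2-methylpropanoate
Product: 8 methyl (2R)-2-methyl-3-(TES-oxy)propanoate
Conditions: Et3SiCl, imidazole, CH2Cl2, 0 °C
Reagents that add atoms: chlorotriethylsilane CC[Si](Cl)(CC)CC
Why: Standard silylation, with the TES group chosen because it can later be removed in the presence of a primary TBS ether.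

Step 6
Reactants: 8 silyloxy ester
Product: 9 (2R)-2-methyl-3-(TES-oxy)propanal
Conditions: i-Bu2AlH (1.05 equiv), CH2Cl2, −78 °C; aq. potassium sodium tartrate
Reagents that add atoms: none
Why: Partial ester reduction stops at the aluminium hemiacetal at −78 °C, and the α-stereocentre should survive if the aldehyde is kept cold and used at once.

Step 7
Reactants: 9 aldehyde
Product: 10 triethyl{[(2S)-2-methylbut-3-en-1-yl]oxy}silane
Conditions: Ph3PCH3Br, KN(SiMe3)2, THF, −78 to 0 °C
Reagents that add atoms: methyltriphenylphosphonium bromide C[P+](c1ccccc1)(c1ccccc1)c1ccccc1.[Br-]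
Why: Wittig methylenation with the salt-free ylide turns the former ester carbon into the vinyl group without epimerisation; the descriptor changes to (S) only through the CIP priorities.

Step 8
Reactants: 10 alkene; 6 tetronate triflate
Product: 12 (5R)-5-[(TBS-oxy)methyl]-3-methyl-4-[(3S)-3-methyl-4-(TES-oxy)butyl]furan-2(5H)-one, via B-alkyl-9-BBN 11 (not isolated)
Conditions: 9-BBN, THF, 0 °C to rt; then 6, PdCl2(dppf) (5 mol %), AsPh3, 3 M aq. K3PO4, DMF, rt
Reagents that add atoms: none
Why: Anti-Markovnikov hydroboration followed by B-alkyl Suzuki–Miyaura coupling with the vinylogous acyl triflate forms C3a–C4; no stereocentre is formed and the mild base at room temperature should spare the C8a–H centre.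

Step 9
Reactants: 12 butenolide
Product: 13 (3R,4S,5R)-5-[(TBS-oxy)methyl]-3-methyl-4-[(3S)-3-methyl-4-(TES-oxy)butyl]oxolan-2-one
Conditions: H2 (50 bar), 5% Rh on Al2O3, EtOAc, rt
Reagents that add atoms: none
Why: Heterogeneous hydrogenation of the tetrasubstituted butenolide should deliver both hydrogens syn from the face opposite the C8a silyloxymethyl group, which sets C3 and C3a and gives the all-cis lactone; rhodium reduces hindered alkenes without double-bond migration.

Step 10
Reactants: 13 all-cis lactone
Product: 14 the corresponding lactol (oxolan-2-ol, both anomers)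
Conditions: i-Bu2AlH (1.1 equiv), toluene, −78 °C; aq. potassium sodium tartrate
Reagents that add atoms: none
Why: Reduction of a γ-lactone with i-Bu2AlH at −78 °C stops at the lactol, which masks the carbonyl before the carbanion steps and leaves C3 without an acidic hydrogen.

Step 11
Reactants: 14 lactol
Product: 15 (2S)-4-{(2R,3S,4R)-2-[(TBS-oxy)methyl]-5-methoxy-4-methyloxolan-3-yl}-2-methylbutan-1-ol
Conditions: PPTS (cat.), MeOH, 0 °C to rt
Reagents that add atoms: methanol CO
Why: Acid-catalysed acetalisation of the lactol in methanol with simultaneous methanolysis of the primary TES ether, which is markedly more acid-labile than the primary TBS ether.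

Step 12
Reactants: 15 primary alcohol
Product: 16 (2S)-4-{(2R,3S,4R)-2-[(TBS-oxy)methyl]-5-methoxy-4-methyloxolan-3-yl}-2-methylbutanal
Conditions: Dess–Martin periodinane, NaHCO3, CH2Cl2, 0 °C to rt
Reagents that add atoms: none
Why: Buffered Dess–Martin oxidation should give the α-branched aldehyde without epimerising C6 or touching the acetal.

Step 13
Reactants: 16 aldehyde
Product: 17 tert-butyl({(2R,3S,4R)-5-methoxy-4-methyl-3-[(3S)-3-methylpent-4-yn-1-yl]oxolan-2-yl}methoxy)dimethylsilane
Conditions: dimethyl (1-diazo-2-oxopropyl)phosphonate, K2CO3, MeOH, 0 °C to rt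
Reagents that add atoms: dimethyl (1-diazo-2-oxopropyl)phosphonate COP(=O)(OC)C(=[N+]=[N-])C(C)=O
Why: Seyferth–Gilbert homologation with the Ohira–Bestmann reagent gives the terminal alkyne under conditions mild enough for the α-methyl centre C6.

Step 14
Reactants: 17 terminal alkyne; 18 (2S)-2-methyloxirane
Product: 19 (2S,6S)-8-{(2R,3S,4R)-2-[(TBS-oxy)methyl]-5-methoxy-4-methyloxolan-3-yl}-6-methyloct-4-yn-2-ol
Conditions: n-BuLi, THF, −78 °C; DMPU, then 18, −78 °C to rt; aq. NH4Cl
Reagents that add atoms: none
Why: SN2 opening of the epoxide at its unsubstituted carbon by the lithium acetylide forms C1'–C2' and brings in C3' unchanged; a polar co-solvent replaces the usual Lewis acid so that the acetal is not ionised, and no ester is present.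

Step 15
Reactants: 19 homopropargylic alcohol
Product: 20 the O3' TBS ether of 19
Conditions: TBSCl, imidazole, DMF, rt
Reagents that add atoms: tert-butyldimethylsilyl chloride CC(C)(C)[Si](C)(C)Cl
Why: Standard silylation of the secondary alcohol; the bulky, poorly coordinating ether should keep O3' away from rhodium in the key step.

Step 16
Reactants: 20 bis-silyl ether acetal
Product: 21 (3R,4S,5R)-4-[(3S,7S)-7-(TBS-oxy)-3-methyloct-4-yn-1-yl]-5-(hydroxymethyl)-3-methyloxolan-2-ol
Conditions: AcOH/THF/H2O (3:1:1), rt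
Reagents that add atoms: water O
Why: Aqueous acetic acid should hydrolyse the furanoside acetal and the primary silyl ether while the more hindered secondary silyl ether at C3' survives.

Step 17
Reactants: 21 lactol alcohol
Product: 22 (2R,3S,4R)-3-[(3S,7S)-7-(TBS-oxy)-3-methyloct-4-yn-1-yl]-4-methyl-5-oxooxolane-2-carbaldehyde
Conditions: Dess–Martin periodinane (3 equiv), NaHCO3, CH2Cl2, 0 °C to rt; used without storage
Reagents that add atoms: none
Why: Dess–Martin oxidation takes the lactol to the lactone and the primary alcohol to the aldehyde in one operation under buffered, non-basic conditions, which should keep the epimerisable C8a and C3 centres.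

Step 18
Reactants: 22 alkynyl aldehyde
Product: 23 (3R,3aS,6S,8aR)-7-[(1E,3S)-3-(TBS-oxy)butylidene]-3,6-dimethylhexahydro-2H-cyclohepta[b]furan-2,8(3H)-dione
Conditions: [Rh(cod)2]BF4 (10 mol %), dppe (10 mol %), H2 then argon (catalyst activation), acetone, 0.01 M, rt to 50 °C
Reagents that add atoms: none
Why: Proposed new method: oxidative addition of the C8–H bond to cationic monovalent rhodium should give an acyl hydride of trivalent rhodium that holds the tethered alkyne, syn hydrometalation then puts hydride on C1' and rhodium on C7, and reductive elimination forms C7–C8. The closest known reaction type is the rhodium-catalysed intramolecular hydroacylation of 5- and 6-alkynals to α-alkylidene cyclopentanones and cyclohexanones; closure of a 7-alkynal to a cycloheptanone without a chelating heteroatom has not been shown. The ring closes in the 7-exo-dig mode, since the 8-endo mode would have to place an (E)-alkene inside an eight-membered ring. No stereocentre is formed; the (E) geometry of C7=C1' follows from the syn delivery of acyl and hydride. The step needs exo selectivity and reductive elimination faster than decarbonylation: the cis arrangement of formyl group and chain on the lactone keeps the alkyne on the metal, the chelating diphosphine on a cationic centre speeds reductive elimination, and the bulky silyl ether keeps O3' from steering rhodium to C1'. The ester-type oxygen O1 is not counted on as a ligand (it would close a four-membered chelate), and the neutral medium leaves the epimerisable C8a untouched.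

Step 19
Reactants: 23 enone
Product: 24 (3R,3aS,6S,8S,8aR)-7-[(1E,3S)-3-(TBS-oxy)butylidene]-8-hydroxy-3,6-dimethyloctahydro-2H-cyclohepta[b]furan-2-one (8-OH cis to O1)
Conditions: NaBH4, CeCl3·7H2O, MeOH, −78 °C
Reagents that add atoms: none
Why: Luche 1,2-reduction, in which hydride should add to C8 from the convex face anti to the C8a–O1 bond (Felkin–Anh), placing the hydroxyl cis to O1 and leaving lactone and alkene untouched.

Step 20
Reactants: 24 allylic alcohol
Product: 25 the 7,1'-epoxide of 24 (spiro-oxirane at C7, oxirane oxygen on the face of the 8-hydroxyl)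
Conditions: VO(acac)2 (5 mol %), t-BuOOH (in decane), CH2Cl2, 0 °C to rt
Reagents that add atoms: tert-butyl hydroperoxide CC(C)(C)OO
Why: Hydroxyl-directed vanadium-catalysed epoxidation delivers oxygen to the alkene face on which the C8 hydroxyl lies, which should set C7–O cis to C8–OH against the steric bias of the C6 methyl group; C1' follows from the (E) geometry.

Step 21
Reactants: 25 epoxy alcohol; 26 angelic acid
Product: 27 the 8-epi angelate of 25 (ester on C8 trans to the oxirane oxygen)
Conditions: PPh3, DIAD, toluene, 0 °C to rt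
Reagents that add atoms: none
Why: Mitsunobu esterification, in which angelate displaces the C8 alkoxyphosphonium ion with inversion (SN2); the acid reacts as the carboxylate and is never activated at its carbonyl, so its (Z) geometry is not at risk.

Step 22
Reactants: 27 epoxy angelate
Product: 29 (3R,3aS,6S,7S,8S,8aR)-7-[(3S)-3-(TBS-oxy)butanoyl]-7-hydroxy-3,6-dimethyl-2-oxooctahydro-2H-cyclohepta[b]furan-8-yl (2Z)-2-methylbut-2-enoate, via alkoxysulfonium triflate 28 (not isolated)
Conditions: DMSO (10 equiv), TfOH (1.1 equiv), CH2Cl2, −40 to 0 °C; then i-Pr2NEt (4 equiv), 0 °C to rt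
Reagents that add atoms: dimethyl sulfoxide CS(C)=O
Why: Acid-promoted oxidative epoxide opening of the Kornblum/Swern type, in which DMSO should attack C1' from the back (C7 is fully substituted and its ionisation is disfavoured by the acyloxy group on C8) and base collapses the alkoxysulfonium salt to the ketone, so the C7–O bond is never broken and C7 keeps its configuration.

Step 23
Reactants: 29 silyl-protected ketol
Product: 30 target, (3R,3aS,6S,7S,8S,8aR)-7-hydroxy-7-[(3S)-3-hydroxybutanoyl]-3,6-dimethyl-2-oxooctahydro-2H-cyclohepta[b]furan-8-yl (2Z)-2-methylbut-2-enoate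
Conditions: HF·pyridine, pyridine, THF, 0 °C to rt
Reagents that add atoms: none
Why: Silyl ether cleavage with buffered HF·pyridine is non-basic and should spare the angelate, the lactone and the β-hydroxy ketone (no retro-aldol or elimination).

Compound list
1 | methyl (4S)-2,2-dimethyl-1,3-dioxolane-4-carboxylate | COC(=O)[C@@H]1COC(C)(C)O1 | starting material
2 | ethyl propanoate | CCOC(=O)CC | starting material
3 | ethyl 3-[(4S)-2,2-dimethyl-1,3-dioxolan-4-yl]-2-methyl-3-oxopropanoate (both C2 epimers) | CCOC(=O)C(C)C(=O)[C@@H]1COC(C)(C)O1 | intermediate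
4 | (5S)-4-hydroxy-5-(hydroxymethyl)-3-methylfuran-2(5H)-one | O=C1O[C@@H](CO)C(O)=C1C | intermediate
5 | (5S)-5-[(tert-butyldimethylsilyloxy)methyl]-4-hydroxy-3-methylfuran-2(5H)-one | O=C1O[C@@H](CO[Si](C)(C)C(C)(C)C)C(O)=C1C | intermediate
6 | (2S)-2-[(tert-butyldimethylsilyloxy)methyl]-4-methyl-5-oxo-2,5-dihydrofuran-3-yl trifluoromethanesulfonate | O=C1O[C@@H](CO[Si](C)(C)C(C)(C)C)C(OS(=O)(=O)C(F)(F)F)=C1C | intermediate
7 | methyl (2R)-3-hydroxy-2-methylpropanoate | COC(=O)[C@H](C)CO | starting material
8 | methyl (2R)-2-methyl-3-(triethylsilyloxy)propanoate | COC(=O)[C@H](C)CO[Si](CC)(CC)CC | intermediate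
9 | (2R)-2-methyl-3-(triethylsilyloxy)propanal | O=C[C@H](C)CO[Si](CC)(CC)CC | intermediate
10 | triethyl{[(2S)-2-methylbut-3-en-1-yl]oxy}silane | C=C[C@H](C)CO[Si](CC)(CC)CC | intermediate
11 | 9-[(3S)-3-methyl-4-(triethylsilyloxy)butyl]-9-borabicyclo[3.3.1]nonane | CC[Si](CC)(CC)OC[C@@H](C)CCB1C2CCCC1CCC2 | intermediate (not isolated)
12 | (5R)-5-[(tert-butyldimethylsilyloxy)methyl]-3-methyl-4-[(3S)-3-methyl-4-(triethylsilyloxy)butyl]furan-2(5H)-one | O=C1O[C@@H](CO[Si](C)(C)C(C)(C)C)C(CC[C@H](C)CO[Si](CC)(CC)CC)=C1C | intermediate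
13 | (3R,4S,5R)-5-[(tert-butyldimethylsilyloxy)methyl]-3-methyl-4-[(3S)-3-methyl-4-(triethylsilyloxy)butyl]oxolan-2-one (3,4,5-all-cis) | CC(C)(C)[Si](C)(C)OC[C@@H]1OC(=O)[C@H](C)[C@@H]1CC[C@H](C)CO[Si](CC)(CC)CC | intermediate
14 | (3R,4S,5R)-5-[(tert-butyldimethylsilyloxy)methyl]-3-methyl-4-[(3S)-3-methyl-4-(triethylsilyloxy)butyl]oxolan-2-ol (both anomers) | CC(C)(C)[Si](C)(C)OC[C@@H]1OC(O)[C@H](C)[C@@H]1CC[C@H](C)CO[Si](CC)(CC)CC | intermediate
15 | (2S)-4-{(2R,3S,4R)-2-[(tert-butyldimethylsilyloxy)methyl]-5-methoxy-4-methyloxolan-3-yl}-2-methylbutan-1-ol (both anomers) | CC(C)(C)[Si](C)(C)OC[C@@H]1OC(OC)[C@H](C)[C@@H]1CC[C@H](C)CO | intermediate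
16 | (2S)-4-{(2R,3S,4R)-2-[(tert-butyldimethylsilyloxy)methyl]-5-methoxy-4-methyloxolan-3-yl}-2-methylbutanal (both anomers) | CC(C)(C)[Si](C)(C)OC[C@@H]1OC(OC)[C@H](C)[C@@H]1CC[C@H](C)C=O | intermediate
17 | tert-butyl({(2R,3S,4R)-5-methoxy-4-methyl-3-[(3S)-3-methylpent-4-yn-1-yl]oxolan-2-yl}methoxy)dimethylsilane (both anomers) | CC(C)(C)[Si](C)(C)OC[C@@H]1OC(OC)[C@H](C)[C@@H]1CC[C@H](C)C#C | intermediate
18 | (2S)-2-methyloxirane | C[C@H]1CO1 | starting material
19 | (2S,6S)-8-{(2R,3S,4R)-2-[(tert-butyldimethylsilyloxy)methyl]-5-methoxy-4-methyloxolan-3-yl}-6-methyloct-4-yn-2-ol (both anomers) | CC(C)(C)[Si](C)(C)OC[C@@H]1OC(OC)[C@H](C)[C@@H]1CC[C@H](C)C#CC[C@H](C)O | intermediate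
20 | tert-butyldimethylsilyl ether of 19 at the C3' oxygen (both anomers) | CC(C)(C)[Si](C)(C)OC[C@@H]1OC(OC)[C@H](C)[C@@H]1CC[C@H](C)C#CC[C@H](C)O[Si](C)(C)C(C)(C)C | intermediate
21 | (3R,4S,5R)-4-[(3S,7S)-7-(tert-butyldimethylsilyloxy)-3-methyloct-4-yn-1-yl]-5-(hydroxymethyl)-3-methyloxolan-2-ol (both anomers) | OC[C@@H]1OC(O)[C@H](C)[C@@H]1CC[C@H](C)C#CC[C@H](C)O[Si](C)(C)C(C)(C)C | intermediate
22 | (2R,3S,4R)-3-[(3S,7S)-7-(tert-butyldimethylsilyloxy)-3-methyloct-4-yn-1-yl]-4-methyl-5-oxooxolane-2-carbaldehyde (2,3,4-all-cis) | O=C[C@@H]1OC(=O)[C@H](C)[C@@H]1CC[C@H](C)C#CC[C@H](C)O[Si](C)(C)C(C)(C)C | intermediate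
23 | (3R,3aS,6S,8aR)-7-[(1E,3S)-3-(tert-butyldimethylsilyloxy)butylidene]-3,6-dimethylhexahydro-2H-cyclohepta[b]furan-2,8(3H)-dione | O=C1[C@@H]2OC(=O)[C@H](C)[C@@H]2CC[C@H](C)/C1=C\C[C@H](C)O[Si](C)(C)C(C)(C)C | intermediate
24 | (3R,3aS,6S,8S,8aR)-7-[(1E,3S)-3-(tert-butyldimethylsilyloxy)butylidene]-8-hydroxy-3,6-dimethyloctahydro-2H-cyclohepta[b]furan-2-one (8-OH cis to O1) | O[C@@H]1[C@@H]2OC(=O)[C@H](C)[C@@H]2CC[C@H](C)/C1=C\C[C@H](C)O[Si](C)(C)C(C)(C)C | intermediate
25 | 7,1'-epoxide of 24: spiro-oxirane at C7 with its oxygen on the face of the 8-hydroxyl, C1' bearing the (2S)-2-(tert-butyldimethylsilyloxy)propyl group | O[C@@H]1[C@@H]2OC(=O)[C@H](C)[C@@H]2CC[C@H](C)[C@]13O[C@H]3C[C@H](C)O[Si](C)(C)C(C)(C)C | intermediate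
26 | angelic acid, (2Z)-2-methylbut-2-enoic acid | C/C=C(/C)C(=O)O | starting material
27 | (2Z)-2-methylbut-2-enoate of the C8 epimer of 25 (ester oxygen on C8 trans to the oxirane oxygen and to O1) | C/C=C(/C)C(=O)O[C@H]1[C@@H]2OC(=O)[C@H](C)[C@@H]2CC[C@H](C)[C@]13O[C@H]3C[C@H](C)O[Si](C)(C)C(C)(C)C | intermediate
28 | dimethyl{[C1' of the opened epoxide]oxy}sulfonium triflate: 7-hydroxy, 1'-O-dimethylsulfonio derivative of 27 | C/C=C(/C)C(=O)O[C@H]1[C@@H]2OC(=O)[C@H](C)[C@@H]2CC[C@H](C)[C@@]1(O)[C@H](O[S+](C)C)C[C@H](C)O[Si](C)(C)C(C)(C)C.[O-]S(=O)(=O)C(F)(F)F | intermediate (not isolated)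
29 | (3R,3aS,6S,7S,8S,8aR)-7-[(3S)-3-(tert-butyldimethylsilyloxy)butanoyl]-7-hydroxy-3,6-dimethyl-2-oxooctahydro-2H-cyclohepta[b]furan-8-yl (2Z)-2-methylbut-2-enoate | C/C=C(/C)C(=O)O[C@H]1[C@@H]2OC(=O)[C@H](C)[C@@H]2CC[C@H](C)[C@@]1(O)C(=O)C[C@H](C)O[Si](C)(C)C(C)(C)C | intermediate
30 | (3R,3aS,6S,7S,8S,8aR)-7-hydroxy-7-[(3S)-3-hydroxybutanoyl]-3,6-dimethyl-2-oxooctahydro-2H-cyclohepta[b]furan-8-yl (2Z)-2-methylbut-2-enoate | C/C=C(/C)C(=O)O[C@H]1[C@@H]2OC(=O)[C@H](C)[C@@H]2CC[C@H](C)[C@@]1(O)C(=O)C[C@H](C)O | target

Total step count: 23. Longest linear sequence: 20 steps (1 to 30 through steps 1–4 and 8–23); the alkene branch (7 to 10) has 3 steps.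

Steps most likely to fail

Step 18. The acyl rhodium hydride may lose carbon monoxide before the slow seven-membered closure, which also ties up the catalyst as a carbonyl complex, or hydride may add with the opposite regiochemistry. The fallback sets out from 22 and uses the known nickel-catalysed reductive alkyne–aldehyde cyclisation (Ni(cod)2, PBu3, Et3B, toluene, rt). Zerovalent nickel couples aldehyde and alkyne to an oxanickelacycle, and the borane supplies the hydride, so the same C7–C8 bond should form by exo, syn addition. This should give the (E)-allylic alcohol as a mixture of C8 epimers F1, and Dess–Martin oxidation of the (E)-allylic alcohol F1 comes back to the route at 23.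

Step 22. The protonated epoxide may ionise at the tertiary C7, followed by participation of the C8 ester carbonyl or a 1,2-shift, instead of backside attack of DMSO at C1'. The fallback sets out from 24 and replaces steps 20 to 22. Hydrogen-bond-directed dihydroxylation with stoichiometric OsO4 and TMEDA (CH2Cl2, −78 °C; osmate ester cleaved with ethylenediamine) on the face of the C8 hydroxyl should give the 7,8,1'-triol F2. Oxoammonium oxidation (TEMPO cat., PhI(OAc)2, CH2Cl2) of the less hindered and electron-richer side-chain carbinol of the triol F2 should give the keto diol F3. Mitsunobu esterification of the keto diol F3 with 26 (PPh3, DIAD) inverts the secondary C8 carbinol, the tertiary one being inert, and comes back to the route at 29.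

Step 21. Substitution at the hindered C8 alkoxyphosphonium ion may be slow, so that elimination towards C8a or acyl transfer with retention competes. The fallback sets out from 25: chloromethanesulfonyl chloride and pyridine should give the chloromethanesulfonate F4. Displacement of the chloromethanesulfonate F4 with caesium angelate (from 26 and Cs2CO3) and 18-crown-6 in toluene at 60 °C should proceed with inversion and comes back to the route at 27.

Further compounds
F1 | step 18 | (3R,3aS,6S,8aR)-7-[(1E,3S)-3-(tert-butyldimethylsilyloxy)butylidene]-8-hydroxy-3,6-dimethyloctahydro-2H-cyclohepta[b]furan-2-one, both C8 epimers | OC1[C@@H]2OC(=O)[C@H](C)[C@@H]2CC[C@H](C)/C1=C\C[C@H](C)O[Si](C)(C)C(C)(C)C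
F2 | step 22 | 7,8-dihydroxy-7-[(3S)-3-(tert-butyldimethylsilyloxy)-1-hydroxybutyl]-3,6-dimethyloctahydro-2H-cyclohepta[b]furan-2-one, 7-OH and 8-OH cis to O1, C1'–O from syn addition | O[C@@H]1[C@@H]2OC(=O)[C@H](C)[C@@H]2CC[C@H](C)[C@@]1(O)[C@@H](O)C[C@H](C)O[Si](C)(C)C(C)(C)C
F3 | step 22 | 7-[(3S)-3-(tert-butyldimethylsilyloxy)butanoyl]-7,8-dihydroxy-3,6-dimethyloctahydro-2H-cyclohepta[b]furan-2-one, 7-OH and 8-OH cis to O1 | O[C@@H]1[C@@H]2OC(=O)[C@H](C)[C@@H]2CC[C@H](C)[C@@]1(O)C(=O)C[C@H](C)O[Si](C)(C)C(C)(C)C
F4 | step 21 | chloromethanesulfonate of 25 at the C8 oxygen | ClCS(=O)(=O)O[C@@H]1[C@@H]2OC(=O)[C@H](C)[C@@H]2CC[C@H](C)[C@]13O[C@H]3C[C@H](C)O[Si](C)(C)C(C)(C)C
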